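**Plan**

1. Numbering (carotane): C1 = quaternary ring-fusion carbon (CH3-15), C2, C3, C4 = isopropyl carbinol, C5 = ring-fusion CH, C6 = ester carbon, C7=C8 (CH3-14), C9 = allylic carbinol, C10; ring A = C1–C5, ring B = C1, C5–C10. The α face carries H5, the isopropyl group and the C6 oxygen; the β face carries CH3-15 and the C4 and C9 oxygens.
2. Cuts, in retrosynthetic order: ester C6–O; C9–H (enone reduction) and C7=C8 (dehydrogenation); C6–O/C5–H (hydroboration of C5=C6); C8–C14 (enolate methylation); C10–C1 (Claisen shift); C6–C7 (Grignard addition); C1–C5 (aldol), back to (S)-terpinen-4-ol, bromide 7 and acid 19.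
3. Enabling feature: the C9 oxygen and C6 are 1,4 across ring B through C7–C8, and C9(=O)–C10–C1–C5=C6 is a γ,δ-unsaturated ketone around the quaternary C1. The oxygen that ends on C9 is therefore first bonded to C6 in a temporary 2-methylideneoxolane (O, C6, C7, C8, C9; absent from the target). Its [3,3] shift forms C10–C1, cleaves C6–O and expands the five-membered ether into the seven-membered carbocycle.
4. Forward: the cyclohexene of terpinen-4-ol is cut and re-closed to the cyclopentene (ring A); the C6–C10 chain is added; oxolane formation and the Claisen shift close ring B; C14, the C6 oxygen, the ester, C7=C8 and the C9 carbinol follow.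
5. Stereochemistry: C4 comes from the chiral pool; the temporary C6 carbinol is set by CBS reduction and relayed to C1 by the Claisen shift; C5 and C6 are set together by syn hydroboration anti to CH3-15 and the C4 oxygen; C9 is set by a second CBS reduction.

Key step: step 7

Assumption: (S)-(+)-terpinen-4-ol is used as enantiopure commercial material.
Remark: bicyclic compounds are named with azulene locants (C3 = carotane C4, C3a = C5, C4 = C6, C6 = C8, C7 = C9, C8a = C1); the discussion uses carotane numbers.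

**Route**

Step 1
Reactants: 1 (S)-(+)-terpinen-4-ol
Product: 2 triethyl{[(1S)-4-methyl-1-(propan-2-yl)cyclohex-3-en-1-yl]oxy}silane
Conditions: Et3SiOTf, 2,6-lutidine, CH2Cl2, 0 → 23 °C
Reagents that add atoms: triethylsilyl trifluoromethanesulfonate, CC[Si](CC)(CC)OS(=O)(=O)C(F)(F)F
Why: Silyl triflate/lutidine silylation of a hindered tertiary alcohol (protecting-group installation) masks the C4 oxygen as a poor leaving group for step 3 and as a bulky β-face substituent for step 10.

Step 2
Reactants: 2 triethylsilyl ether of terpinen-4-ol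
Product: 4 (3S)-6-oxo-3-(propan-2-yl)-3-[(triethylsilyl)oxy]heptanal, via ozonide 3 (not isolated)
Conditions: O3, CH2Cl2, −78 °C; then PPh3, −78 → 23 °C
Reagents that add atoms: ozone, [O-][O+]=O
Why: Ozonolysis with reductive work-up cleaves the only C=C bond to the 1,6-keto aldehyde and leaves the quaternary silyloxy centre untouched.

Step 3
Reactants: 4 keto aldehyde
Product: 6 (5R)-2-methyl-5-(propan-2-yl)-5-[(triethylsilyl)oxy]cyclopent-1-ene-1-carbaldehyde, via aldol adduct 5 (not isolated)
Conditions: piperidine (20 mol%), AcOH (20 mol%), toluene, 70 °C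
Reagents that add atoms: none
Why: Amine/acid-catalysed intramolecular aldol condensation (the aldehyde enamine adds 5-exo to the methyl ketone, then water is lost), the reaction type that converts terpene-derived 1,6-keto aldehydes into 2-methylcyclopentenecarbaldehydes; the silyl ether on the other β-carbon is the poorer leaving group, so dehydration should go toward C1.

Step 4
Reactants: 6 cyclopentenecarbaldehyde; 7 (4-bromobut-1-yn-1-yl)trimethylsilane
Product: 8 1-[(5R)-2-methyl-5-(propan-2-yl)-5-[(triethylsilyl)oxy]cyclopent-1-en-1-yl]-5-(trimethylsilyl)pent-4-yn-1-ol (both C1 epimers)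
Conditions: 7, Mg, THF, 23 °C; then 6, THF, −78 → 0 °C; pH 7 buffer
Reagents that add atoms: none
Why: 1,2-Addition of a primary alkyl Grignard reagent to the hindered enal (the β-carbon is fully substituted, so conjugate addition is not expected); the new carbinol centre is not controlled here and is erased in step 5.

Step 5
Reactants: 8 allylic alcohol (epimers)
Product: 9 1-[(5R)-2-methyl-5-(propan-2-yl)-5-[(triethylsilyl)oxy]cyclopent-1-en-1-yl]-5-(trimethylsilyl)pent-4-yn-1-one
Conditions: Dess–Martin periodinane (1,1,1-triacetoxy-1,1-dihydro-1,2-benziodoxol-3(1H)-one), NaHCO3, CH2Cl2, 0 → 23 °C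
Reagents that add atoms: none
Why: Dess–Martin oxidation of the secondary allylic alcohol under buffered conditions converges both epimers to the enone and spares both silyl groups.

Step 6
Reactants: 9 enone
Product: 11 (1S)-1-[(5R)-2-methyl-5-(propan-2-yl)-5-[(triethylsilyl)oxy]cyclopent-1-en-1-yl]pent-4-yn-1-ol, via silylated alkynol 10 (not isolated)
Conditions: (R)-tetrahydro-1-methyl-3,3-diphenyl-1H,3H-pyrrolo[1,2-c][1,3,2]oxazaborole [(R)-Me-CBS, 20 mol%], BH3·SMe2, THF, −30 → 0 °C; MeOH; then K2CO3, MeOH, 23 °C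
Reagents that add atoms: none
Why: Corey–Bakshi–Shibata reduction in which the tetrasubstituted cyclopentenyl group is the large and the CH2 chain the small substituent, so the (R)-oxazaborolidine should give the (S)-carbinol at C6 by reagent control; methanolic K2CO3 then protodesilylates the alkyne without touching the tertiary triethylsilyl ether.

Step 7
Reactants: 11 alkynol
Product: 13 (3R,8aR)-8a-methyl-3-(propan-2-yl)-3-[(triethylsilyl)oxy]-1,2,3,5,6,8a-hexahydroazulen-7(8H)-one, via methylideneoxolane 12 (not isolated)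
Conditions: Ag2CO3 (10 mol%), toluene, 80 °C; filtration through Celite; then 170 °C, sealed tube
Reagents that add atoms: none
Why: Monovalent silver activates the terminal alkyne so that the C6 hydroxyl adds in a 5-exo-dig mode to give the 2-methylideneoxolane 12 (ring: O, C6, C7, C8, C9), an allyl vinyl ether C10=C9–O–C6–C5=C1 whose two halves are tied by C7–C8; on heating, a concerted [3,3]-sigmatropic (Claisen) shift forms C10–C1, breaks C6–O and leaves C9=O and C5=C6. The closest known reaction type is the cycloisomerization–Claisen ring expansion of 1-alkenylpent-4-yn-1-ols (2-methylidene-5-vinyloxolanes) to cyclohept-4-enones. The oxolane closes by 5-exo-dig oxymetalation, and the seven-membered carbocycle arises by ring expansion through a bicyclic boat-like six-centre transition state, formally a 7-endo closure onto C1. The only new stereocentre, quaternary C1, is fixed by suprafacial 1,3-chirality transfer from C6: the C7–C8 tether forces C7 cis to C1 in the new C5=C6 bond, so the breaking C6–O bond and the incoming C10 lie on the same face of the cyclopentene, which for the (6S) carbinol is the α face, giving (1R). The step needs exo oxymetalation and survival of the exocyclic enol ether (no drift to the endocyclic 2-methyl-4,5-dihydrofuran, no ionization of the doubly allylic C6–O bond), which the terminal alkyne and the basic, acid-free carbonate medium should secure.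

Step 8
Reactants: 13 cycloheptenone
Product: 15 (3R,8aR)-6,8a-dimethyl-3-(propan-2-yl)-3-[(triethylsilyl)oxy]-1,2,3,5,6,8a-hexahydroazulen-7(8H)-one (both C6 epimers), via lithium enolate 14 (not isolated)
Conditions: LiN(iPr)2 (LDA), THF, −78 °C; then MeI, −78 → −40 °C
Reagents that add atoms: iodomethane, CI
Why: Kinetic deprotonation should occur at C8, the α-methylene remote from the quaternary C1 (C10 is neopentyl), and C-methylation of the enolate installs C14 (enolate alkylation); the new C8 centre is inconsequential because it becomes sp2 in step 13.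

Step 9
Reactants: 15 methyl ketone
Product: 16 (3'R,8a'R)-6',8a'-dimethyl-3'-(propan-2-yl)-3'-[(triethylsilyl)oxy]-1',2',3',5',6',8a'-hexahydro-8'H-spiro[1,3-dioxolane-2,7'-azulene] (both C6' epimers)
Conditions: Me3SiOCH2CH2OSiMe3, Me3SiOTf (5 mol%), CH2Cl2, −78 → −20 °C
Reagents that add atoms: 1,2-bis(trimethylsilyloxy)ethane, C[Si](C)(C)OCCO[Si](C)(C)C
Why: Aprotic silyl-triflate-catalysed ketalization converts hindered ketones at low temperature, spares the allylic tertiary silyl ether and masks C9=O against borane.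

Step 10
Reactants: 16 ketal alkene
Product: 18 (3'R,3a'S,4'S,8a'R)-6',8a'-dimethyl-3'-(propan-2-yl)-3'-[(triethylsilyl)oxy]octahydro-1'H-spiro[1,3-dioxolane-2,7'-azulen]-4'-ol (both C6' epimers), via alkylborane 17 (not isolated)
Conditions: BH3·THF, THF, 0 → 23 °C; then NaOH, H2O2, H2O, 0 °C
Reagents that add atoms: hydrogen peroxide, OO
Why: Hydroboration–oxidation adds H and B syn across the trisubstituted C5=C6 bond with boron at the less substituted C6, from the α face opposite both the angular CH3-15 and the C4 silyloxy group (the mode in which Δ5-steroids give 5α,6α products), so C5–H, C6–O and the trans ring fusion are set together; the oxidation proceeds with retention.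

Step 11
Reactants: 18 secondary alcohol; 19 4-acetoxy-3-methoxybenzoic acid
Product: 20 (3'R,3a'S,4'S,8a'R)-6',8a'-dimethyl-3'-(propan-2-yl)-3'-[(triethylsilyl)oxy]octahydro-1'H-spiro[1,3-dioxolane-2,7'-azulen]-4'-yl 4-acetoxy-3-methoxybenzoate (both C6' epimers)
Conditions: dicyclohexylcarbodiimide, 4-(dimethylamino)pyridine, CH2Cl2, 23 → 40 °C
Reagents that add atoms: none
Why: Steglich esterification acylates the only free hydroxyl with retention at C6, the position at which related carotane diols are known to accept aroyl groups; the phenol is carried as its acetate.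

Step 12
Reactants: 20 ester ketal
Product: 21 (3R,3aS,4S,8aR)-3-hydroxy-6,8a-dimethyl-7-oxo-3-(propan-2-yl)decahydroazulen-4-yl 4-acetoxy-3-methoxybenzoate (both C6 epimers)
Conditions: HF (48% aq.), MeCN, 0 → 23 °C
Reagents that add atoms: water, O
Why: Aqueous HF hydrolyses the dioxolane and cleaves the tertiary triethylsilyl ether in one operation (acetal hydrolysis and desilylation), while the benzoate and the aryl acetate should survive.

Step 13
Reactants: 21 keto ester
Product: 22 (3R,3aS,4S,8aR)-3-hydroxy-6,8a-dimethyl-7-oxo-3-(propan-2-yl)-1,2,3,3a,4,7,8,8a-octahydroazulen-4-yl 4-acetoxy-3-methoxybenzoate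
Conditions: IBX (2-iodoxybenzoic acid), DMSO/fluorobenzene, 70 °C
Reagents that add atoms: none
Why: IBX dehydrogenation of a ketone to the enone can only give C7=C8, because C10 is flanked by the quaternary C1 and has no β-hydrogen; this removes the C8 centre, and the tertiary alcohol, the ester and the aryl acetate are inert to IBX whereas a free phenol would not be.

Step 14
Reactants: 22 enone
Product: 24 (3R,3aS,4S,7R,8aR)-3,7-dihydroxy-6,8a-dimethyl-3-(propan-2-yl)-1,2,3,3a,4,7,8,8a-octahydroazulen-4-yl 4-hydroxy-3-methoxybenzoate, via acetate 23 (not isolated)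
Conditions: (S)-tetrahydro-1-methyl-3,3-diphenyl-1H,3H-pyrrolo[1,2-c][1,3,2]oxazaborole [(S)-Me-CBS, 30 mol%], BH3·SMe2, THF, −30 °C; MeOH; then K2CO3, MeOH, 0 → 23 °C
Reagents that add atoms: none
Why: Corey–Bakshi–Shibata 1,2-reduction of the α-methyl enone (alkenyl C8 large, C10H2 small) with the (S)-oxazaborolidine should give the (9R) allylic alcohol, the sense that also corresponds to hydride approach anti to CH3-15; K2CO3 in methanol then cleaves the phenolic acetate selectively (aryl acetate methanolysis), the hindered alkyl benzoate being far slower and deactivated further once the phenoxide forms.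

**Compound list**

1 | (S)-(+)-terpinen-4-ol, (1S)-4-methyl-1-(propan-2-yl)cyclohex-3-en-1-ol | CC1=CC[C@](O)(C(C)C)CC1 | starting material
2 | triethyl{[(1S)-4-methyl-1-(propan-2-yl)cyclohex-3-en-1-yl]oxy}silane | CC1=CC[C@](O[Si](CC)(CC)CC)(C(C)C)CC1 | intermediate
3 | ozonide of 2, (4S)-1-methyl-4-(propan-2-yl)-4-[(triethylsilyl)oxy]-7,8,9-trioxabicyclo[4.2.1]nonane (bridge diastereomers) | CC12OOC(O1)C[C@](O[Si](CC)(CC)CC)(C(C)C)CC2 | intermediate
4 | (3S)-6-oxo-3-(propan-2-yl)-3-[(triethylsilyl)oxy]heptanal | O=CC[C@](O[Si](CC)(CC)CC)(C(C)C)CCC(C)=O | intermediate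
5 | (5R)-2-hydroxy-2-methyl-5-(propan-2-yl)-5-[(triethylsilyl)oxy]cyclopentane-1-carbaldehyde (diastereomers at C1 and C2) | O=CC1C(C)(O)CC[C@@]1(O[Si](CC)(CC)CC)C(C)C | intermediate
6 | (5R)-2-methyl-5-(propan-2-yl)-5-[(triethylsilyl)oxy]cyclopent-1-ene-1-carbaldehyde | O=CC1=C(C)CC[C@@]1(O[Si](CC)(CC)CC)C(C)C | intermediate
7 | (4-bromobut-1-yn-1-yl)trimethylsilane | C[Si](C)(C)C#CCCBr | starting material
8 | 1-[(5R)-2-methyl-5-(propan-2-yl)-5-[(triethylsilyl)oxy]cyclopent-1-en-1-yl]-5-(trimethylsilyl)pent-4-yn-1-ol (both C1 epimers) | C[Si](C)(C)C#CCCC(O)C1=C(C)CC[C@@]1(O[Si](CC)(CC)CC)C(C)C | intermediate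
9 | 1-[(5R)-2-methyl-5-(propan-2-yl)-5-[(triethylsilyl)oxy]cyclopent-1-en-1-yl]-5-(trimethylsilyl)pent-4-yn-1-one | C[Si](C)(C)C#CCCC(=O)C1=C(C)CC[C@@]1(O[Si](CC)(CC)CC)C(C)C | intermediate
10 | (1S)-1-[(5R)-2-methyl-5-(propan-2-yl)-5-[(triethylsilyl)oxy]cyclopent-1-en-1-yl]-5-(trimethylsilyl)pent-4-yn-1-ol | C[Si](C)(C)C#CCC[C@H](O)C1=C(C)CC[C@@]1(O[Si](CC)(CC)CC)C(C)C | intermediate
11 | (1S)-1-[(5R)-2-methyl-5-(propan-2-yl)-5-[(triethylsilyl)oxy]cyclopent-1-en-1-yl]pent-4-yn-1-ol | C#CCC[C@H](O)C1=C(C)CC[C@@]1(O[Si](CC)(CC)CC)C(C)C | intermediate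
12 | (2S)-5-methylidene-2-[(5R)-2-methyl-5-(propan-2-yl)-5-[(triethylsilyl)oxy]cyclopent-1-en-1-yl]oxolane | C=C1CC[C@H](O1)C2=C(C)CC[C@@]2(O[Si](CC)(CC)CC)C(C)C | intermediate
13 | (3R,8aR)-8a-methyl-3-(propan-2-yl)-3-[(triethylsilyl)oxy]-1,2,3,5,6,8a-hexahydroazulen-7(8H)-one | O=C1CCC=C2[C@](O[Si](CC)(CC)CC)(C(C)C)CC[C@]2(C)C1 | intermediate
14 | lithium enolate of 13 (C8=C9 enolate, carotane numbering) | [Li+].[O-]C1=CCC=C2[C@](O[Si](CC)(CC)CC)(C(C)C)CC[C@]2(C)C1 | intermediate
15 | (3R,8aR)-6,8a-dimethyl-3-(propan-2-yl)-3-[(triethylsilyl)oxy]-1,2,3,5,6,8a-hexahydroazulen-7(8H)-one (both C6 epimers) | O=C1C(C)CC=C2[C@](O[Si](CC)(CC)CC)(C(C)C)CC[C@]2(C)C1 | intermediate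
16 | (3'R,8a'R)-6',8a'-dimethyl-3'-(propan-2-yl)-3'-[(triethylsilyl)oxy]-1',2',3',5',6',8a'-hexahydro-8'H-spiro[1,3-dioxolane-2,7'-azulene] (both C6' epimers) | CC1CC=C2[C@](O[Si](CC)(CC)CC)(C(C)C)CC[C@]2(C)CC13OCCO3 | intermediate
17 | monoalkylborane from 16: BH2 on C4' and H on C3a', both on the α face (same spatial arrangement as 18) | B[C@H]1CC(C)C2(OCCO2)C[C@@]3(C)CC[C@@](O[Si](CC)(CC)CC)(C(C)C)[C@H]13 | intermediate
18 | (3'R,3a'S,4'S,8a'R)-6',8a'-dimethyl-3'-(propan-2-yl)-3'-[(triethylsilyl)oxy]octahydro-1'H-spiro[1,3-dioxolane-2,7'-azulen]-4'-ol (both C6' epimers) | O[C@H]1CC(C)C2(OCCO2)C[C@@]3(C)CC[C@@](O[Si](CC)(CC)CC)(C(C)C)[C@H]13 | intermediate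
19 | 4-acetoxy-3-methoxybenzoic acid | COc1cc(C(=O)O)ccc1OC(C)=O | starting material
20 | (3'R,3a'S,4'S,8a'R)-6',8a'-dimethyl-3'-(propan-2-yl)-3'-[(triethylsilyl)oxy]octahydro-1'H-spiro[1,3-dioxolane-2,7'-azulen]-4'-yl 4-acetoxy-3-methoxybenzoate (both C6' epimers) | COc1cc(C(=O)O[C@H]2CC(C)C3(OCCO3)C[C@@]4(C)CC[C@@](O[Si](CC)(CC)CC)(C(C)C)[C@H]24)ccc1OC(C)=O | intermediate
21 | (3R,3aS,4S,8aR)-3-hydroxy-6,8a-dimethyl-7-oxo-3-(propan-2-yl)decahydroazulen-4-yl 4-acetoxy-3-methoxybenzoate (both C6 epimers) | COc1cc(C(=O)O[C@H]2CC(C)C(=O)C[C@@]3(C)CC[C@@](O)(C(C)C)[C@H]23)ccc1OC(C)=O | intermediate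
22 | (3R,3aS,4S,8aR)-3-hydroxy-6,8a-dimethyl-7-oxo-3-(propan-2-yl)-1,2,3,3a,4,7,8,8a-octahydroazulen-4-yl 4-acetoxy-3-methoxybenzoate | COc1cc(C(=O)O[C@H]2C=C(C)C(=O)C[C@@]3(C)CC[C@@](O)(C(C)C)[C@H]23)ccc1OC(C)=O | intermediate
23 | (3R,3aS,4S,7R,8aR)-3,7-dihydroxy-6,8a-dimethyl-3-(propan-2-yl)-1,2,3,3a,4,7,8,8a-octahydroazulen-4-yl 4-acetoxy-3-methoxybenzoate | COc1cc(C(=O)O[C@H]2C=C(C)[C@H](O)C[C@@]3(C)CC[C@@](O)(C(C)C)[C@H]23)ccc1OC(C)=O | intermediate
24 | (3R,3aS,4S,7R,8aR)-3,7-dihydroxy-6,8a-dimethyl-3-(propan-2-yl)-1,2,3,3a,4,7,8,8a-octahydroazulen-4-yl 4-hydroxy-3-methoxybenzoate | COc1cc(C(=O)O[C@H]2C=C(C)[C@H](O)C[C@@]3(C)CC[C@@](O)(C(C)C)[C@H]23)ccc1O | target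

**Step count and risks**

Total steps: 14. Longest linear sequence: 14 steps (1 → 24); 7 and 19 are bought.

Steps most likely to fail:

Step 3. The silyloxy group may be lost by β-elimination from the aldehyde enamine before the ring closes, or the aldol may dehydrate toward C4 instead of C1. The fallback sets out from 4 and returns at 6. The ring closure is run at 23 °C (pyrrolidine, AcOH, Et2O) and stopped at aldol 5. Its free tertiary hydroxyl, the only acylable oxygen, is acetylated (Ac2O, 4-(dimethylamino)pyridine, Et3N, CH2Cl2) to the aldol acetate F1. DBU then removes acetic acid by E1cB elimination, which can only go toward C1, and gives 6.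

Step 7. The exocyclic enol ether may drift to the endocyclic isomer, or the doubly allylic C6–O bond may ionize on the metal, before the slow, congested [3,3] shift takes place. The fallback sets out from 11 and returns at 13. Tetrabutylammonium fluoride removes the silyl ether to give the diol F2. With MeLi (10 mol%) in phenetole at 180 °C the C6 alkoxide itself adds 5-exo-dig to the alkyne, with no Lewis-acidic metal present, giving the hydroxy methylideneoxolane F3, which rearranges in the same flask to the hydroxy ketone F4. Re-silylation (Et3SiOTf, 2,6-lutidine) gives 13.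

Step 10. Borane may add with poor facial selectivity, attack from the β face giving the cis-fused C5,C6-epimeric alcohol. The fallback sets out from 16 and returns at 21. The crude hydroboration product is oxidized (Dess–Martin periodinane) to the C6 ketone F5, which makes the C6 configuration irrelevant. HF·pyridine frees the C4 hydroxyl, and the β-hydroxy ketone F6 is equilibrated at C5 (Et3N, MeOH) to the trans-fused isomer, in which C6 sits cis to the C4 hydroxyl (hydrogen bond to C6=O) and not to the isopropyl group. Me4NBH(OAc)3 in AcOH/MeCN then delivers hydride intramolecularly from the boron bound to the β-oriented C4 oxygen and should give the anti diol F7 with the 6α-hydroxyl. Acylation with 19 (dicyclohexylcarbodiimide, 4-(dimethylamino)pyridine) at the secondary hydroxyl gives the ester F8, and aqueous HF in MeCN opens the dioxolane to 21.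

**Further compounds**

F1 | step 3 | (3R)-2-formyl-1-methyl-3-(propan-2-yl)-3-[(triethylsilyl)oxy]cyclopentyl acetate (diastereomers at C1 and C2) | O=CC1C(C)(OC(C)=O)CC[C@@]1(O[Si](CC)(CC)CC)C(C)C
F2 | step 7 | (1R)-2-[(1S)-1-hydroxypent-4-yn-1-yl]-3-methyl-1-(propan-2-yl)cyclopent-2-en-1-ol | C#CCC[C@H](O)C1=C(C)CC[C@@]1(O)C(C)C
F3 | step 7 | (1R)-3-methyl-2-[(2S)-5-methylideneoxolan-2-yl]-1-(propan-2-yl)cyclopent-2-en-1-ol | C=C1CC[C@H](O1)C2=C(C)CC[C@@]2(O)C(C)C
F4 | step 7 | (3R,8aR)-3-hydroxy-8a-methyl-3-(propan-2-yl)-1,2,3,5,6,8a-hexahydroazulen-7(8H)-one | O=C1CCC=C2[C@](O)(C(C)C)CC[C@]2(C)C1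
F5 | step 10 | (3'R,8a'R)-6',8a'-dimethyl-3'-(propan-2-yl)-3'-[(triethylsilyl)oxy]octahydro-4'H-spiro[1,3-dioxolane-2,7'-azulen]-4'-one (C3a' and C6' epimers) | O=C1CC(C)C2(OCCO2)C[C@@]3(C)CC[C@@](O[Si](CC)(CC)CC)(C(C)C)C13
F6 | step 10 | (3'R,3a'R,8a'R)-3'-hydroxy-6',8a'-dimethyl-3'-(propan-2-yl)octahydro-4'H-spiro[1,3-dioxolane-2,7'-azulen]-4'-one (trans-fused; both C6' epimers) | O=C1CC(C)C2(OCCO2)C[C@@]3(C)CC[C@@](O)(C(C)C)[C@H]13
F7 | step 10 | (3'R,3a'S,4'S,8a'R)-6',8a'-dimethyl-3'-(propan-2-yl)octahydro-1'H-spiro[1,3-dioxolane-2,7'-azulene]-3',4'-diol (both C6' epimers) | O[C@H]1CC(C)C2(OCCO2)C[C@@]3(C)CC[C@@](O)(C(C)C)[C@H]13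
F8 | step 10 | (3'R,3a'S,4'S,8a'R)-3'-hydroxy-6',8a'-dimethyl-3'-(propan-2-yl)octahydro-1'H-spiro[1,3-dioxolane-2,7'-azulen]-4'-yl 4-acetoxy-3-methoxybenzoate (both C6' epimers) | COc1cc(C(=O)O[C@H]2CC(C)C3(OCCO3)C[C@@]4(C)CC[C@@](O)(C(C)C)[C@H]24)ccc1OC(C)=O
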